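The route rests on cutting the C4a–C5 bond of carbocycle B. C4a is alpha to C4=O and beta to N1 in the vinylogous amide N1–C8a=C4a–C4=O of pyridone ring A. It is therefore the only free nucleophilic ring carbon, and C5 is bonded directly to it. An iridium phosphoramidite catalyst turns a tethered (E)-allylic methyl carbonate into an allyl electrophile, which C4a captures at its inner terminus. This one operation closes ring B, sets C5 and leaves a vinyl handle for the phenylpentyl chain. The precursor is a monocyclic N-(4-methoxybenzyl)-3-methoxy-2-methyl-4-pyridone. Its C8a carries a six-carbon chain with the (R)-C8 silyl ether, from methyl (R)-glycidate, and the terminal carbonate.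

Key step: step 6

Remarks
- Numbering: all intermediates carry the atom numbers of the target (N1, C2, C3, C4, C4a, C5–C8, C8a; side chain C1′–C5′). Ring A is the pyridone and ring B the carbocycle.
- Stereochemical bookkeeping: the target is (5S,8R), with the C5 chain and the C8 oxygen cis. Compounds 11 and 13 have the same spatial arrangement but are (5R), because an sp2 C1′ outranks C6. Opening (R)-glycidate at its CH2 group gives the required (R) centre at C8.
- Assumption: the face rule of this catalyst family is untested for a pyridone carbon nucleophile. The (Sa,S,S) ligand is written as the antipode expected to open the Re face of C5. Both antipodes are sold, and the mirror-image ligand is used instead if the first run gives the trans isomer.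
- Assumption: 3-methoxypentane-2,4-dione is taken as a catalogue compound.

Step 1
Reactants: 1 methyl (R)-glycidate
Product: 2 methyl (2R)-2-hydroxyhex-5-enoate
Conditions: allylMgCl (2.4 equiv), CuBr·SMe2 (1.2 equiv), THF/Me2S, −78 °C; then 1, −78 → −50 °C; aq NH4Cl
Reagents that add atoms: allylmagnesium chloride, C=CC[Mg]Cl
Why: Copper-mediated SN2 opening of a terminal epoxide: the diallylcuprate attacks the unsubstituted C3 of the glycidate faster than the ester at −78 °C and never touches the C2–O bond, so the (R) centre (the later C8) is carried over unchanged from the chiral pool.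

Step 2
Reactants: 2 methyl (2R)-2-hydroxyhex-5-enoate
Product: 3 methyl (2R)-2-[(tert-butyldimethylsilyl)oxy]hex-5-enoate
Conditions: TBSCl (1.2 equiv), imidazole (2.5 equiv), DMF, 0 °C → rt
Reagents that add atoms: tert-butyldimethylsilyl chloride, CC(C)(C)[Si](C)(C)Cl
Why: Imidazole-promoted O-silylation of a secondary alcohol, mild enough not to enolise the ester, masks O8, which would otherwise close a tetrahydrofuran onto the allyl unit in step 6.

Step 3
Reactants: 3 methyl (2R)-2-[(tert-butyldimethylsilyl)oxy]hex-5-enoate; 4 3-methoxypentane-2,4-dione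
Product: 6 (7R)-7-[(tert-butyldimethylsilyl)oxy]-3-methoxyundec-10-ene-2,4,6-trione, via dilithio dianion 5 (not isolated)
Conditions: 4 (2.2 equiv), LDA (4.5 equiv), THF, −78 → 0 °C; then 3 (1 equiv), −78 → −20 °C; cold 1 M HCl
Reagents that add atoms: none
Why: Claisen condensation of a 1,3-diketone dianion through its more reactive terminal carbanion: the symmetrical diketone offers only one such site, the inductively activated alpha-silyloxy ester should be acylated faster than it is enolised at −78 °C, and the triketone is held as its enolate until the quench, which shields the C8 hydrogen.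

Step 4
Reactants: 6 (7R)-7-[(tert-butyldimethylsilyl)oxy]-3-methoxyundec-10-ene-2,4,6-trione; 7 4-methoxybenzylamine
Product: 9 6-{(1R)-1-[(tert-butyldimethylsilyl)oxy]pent-4-en-1-yl}-3-methoxy-1-(4-methoxybenzyl)-2-methylpyridin-4(1H)-one, via enaminodiketone 8 (not isolated)
Conditions: 7 (1.5 equiv), AcOH (0.3 equiv), 4 Å MS, toluene, 100 °C
Reagents that add atoms: none
Why: Condensation of a 1,3,5-triketone with a primary amine to an N-substituted 4-pyridone (chelated enaminone at the unhindered acetyl end, then attack of nitrogen on the C8a ketone and loss of water, driven by aromatisation) builds ring A with the benzyl group unambiguously on N1 and avoids both a separate pyranone stage and any N-versus-O alkylation problem.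

Step 5
Reactants: 9 6-{(1R)-1-[(tert-butyldimethylsilyl)oxy]pent-4-en-1-yl}-3-methoxy-1-(4-methoxybenzyl)-2-methylpyridin-4(1H)-one
Product: 10 (2E,6R)-6-[(tert-butyldimethylsilyl)oxy]-6-[5-methoxy-1-(4-methoxybenzyl)-6-methyl-4-oxo-1,4-dihydropyridin-2-yl]hex-2-en-1-yl methyl carbonate
Conditions: allyl methyl carbonate (5 equiv), second-generation Hoveyda–Grubbs catalyst (5 mol %), CH2Cl2, 40 °C; chromatography on AgNO3-impregnated silica to remove the (Z)-isomer
Reagents that add atoms: allyl methyl carbonate, C=CCOC(=O)OC
Why: Olefin cross-metathesis of two unhindered terminal alkenes, pushed toward the cross product by excess of the cheap carbonate and toward the (E)-alkene by equilibration, installs the leaving group only after the strong base of step 3, and geometrically pure (E)-10 matters because (Z)-carbonates react less selectively under iridium catalysis.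

Step 6
Reactants: 10 (2E,6R)-6-[(tert-butyldimethylsilyl)oxy]-6-[5-methoxy-1-(4-methoxybenzyl)-6-methyl-4-oxo-1,4-dihydropyridin-2-yl]hex-2-en-1-yl methyl carbonate
Product: 11 (5R,8R)-8-[(tert-butyldimethylsilyl)oxy]-5-ethenyl-3-methoxy-1-(4-methoxybenzyl)-2-methyl-5,6,7,8-tetrahydroquinolin-4(1H)-one
Conditions: [Ir(cod)Cl]2 (4 mol %), (Sa,S,S)-N,N-bis[1-(2-methoxyphenyl)ethyl] BINOL phosphoramidite (8 mol %), 1,5,7-triazabicyclo[4.4.0]dec-5-ene (10 mol %), THF, rt, 2 h (activation); then 10, THF (0.02 M), 50 °C, no further base
Reagents that add atoms: none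
Why: Proposed new method: the cyclometallated monovalent iridium phosphoramidite complex binds the (E)-alkene of 10 and expels methyl carbonate (which falls apart to CO2 and methoxide) to give a trivalent iridium allyl, C4a of ring A attacks the substituted allyl terminus anti to the metal, and methoxide takes the C4a proton of the sigma adduct so that the pyridone is restored. The closest known reaction type is the iridium-catalysed intramolecular asymmetric allylic Friedel–Crafts alkylation of indoles and pyrroles, in particular 2-tethered indoles that close through C3 to vinyl-tetrahydrocarbazoles; a 4-pyridone has not been used as the carbon nucleophile, but its positions alpha to the carbonyl are where halogenation and Mannich reactions take place. Ring B closes in the 6-exo mode (C4a, C5, C6, C7, C8 and C8a inside, C1′=C2′ outside), while attack at the terminal carbon would need an eight-membered ring and runs against the branched preference of iridium. C5 is controlled by the ligand, which decides the allyl face left open (C4a has to bond to the Re face of C5), and a chair-like closure with the C8 silyl ether axial, away from the N-benzyl CH2, and the allyl unit equatorial leads to the same 5,8-cis isomer, so catalyst and substrate should work together. Site selectivity lies in the substrate: N1 carries the 4-methoxybenzyl group, C3 carries OMe, O8 is silylated and the C4 oxygen cannot reach the allyl unit of its own molecule, so that only dilution is needed against intermolecular O-allylation. Since C8 is already a single enantiomer, leakage in face selectivity or from traces of (Z)-carbonate shows up as the trans diastereomer, which chromatography should remove.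

Step 7
Reactants: 11 (5R,8R)-8-[(tert-butyldimethylsilyl)oxy]-5-ethenyl-3-methoxy-1-(4-methoxybenzyl)-2-methyl-5,6,7,8-tetrahydroquinolin-4(1H)-one; 12 5-phenyl-1-pentene
Product: 13 (5R,8R)-8-[(tert-butyldimethylsilyl)oxy]-3-methoxy-1-(4-methoxybenzyl)-2-methyl-5-[(1E)-5-phenylpent-1-en-1-yl]-5,6,7,8-tetrahydroquinolin-4(1H)-one
Conditions: 12 (4 equiv), second-generation Hoveyda–Grubbs catalyst (5–10 mol %), 1,4-benzoquinone (10 mol %), CH2Cl2, 40 °C
Reagents that add atoms: none
Why: Olefin cross-metathesis between the alpha-branched vinyl group, which homodimerises slowly, and an excess of an unhindered terminal alkene adds exactly the three methylene groups and the phenyl ring that are missing, while benzoquinone intercepts ruthenium hydrides that could move the double bond toward C5.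

Step 8
Reactants: 13 (5R,8R)-8-[(tert-butyldimethylsilyl)oxy]-3-methoxy-1-(4-methoxybenzyl)-2-methyl-5-[(1E)-5-phenylpent-1-en-1-yl]-5,6,7,8-tetrahydroquinolin-4(1H)-one
Product: 14 (5S,8R)-8-[(tert-butyldimethylsilyl)oxy]-3-methoxy-1-(4-methoxybenzyl)-2-methyl-5-(5-phenylpentyl)-5,6,7,8-tetrahydroquinolin-4(1H)-one
Conditions: H2 (1 atm), 5% Pt/C, EtOAc, rt
Reagents that add atoms: none
Why: Heterogeneous catalytic hydrogenation of a 1,2-disubstituted alkene; platinum is preferred to palladium because it causes little double-bond migration and no N-benzyl hydrogenolysis, so C5 keeps its geometry and only its descriptor changes from R to S through the CIP ranking.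

Step 9
Reactants: 14 (5S,8R)-8-[(tert-butyldimethylsilyl)oxy]-3-methoxy-1-(4-methoxybenzyl)-2-methyl-5-(5-phenylpentyl)-5,6,7,8-tetrahydroquinolin-4(1H)-one
Product: 16 (5S,8R)-8-hydroxy-3-methoxy-2-methyl-5-(5-phenylpentyl)-5,6,7,8-tetrahydroquinolin-4(1H)-one, via N-benzylated alcohol 15 (not isolated)
Conditions: TFA/H2O (95:5), anisole (10 equiv), rt then 70 °C; evaporation; aq NaHCO3/MeOH
Reagents that add atoms: none
Why: Acidolysis of both protecting groups: aqueous TFA cleaves the silyl ether at room temperature, on heating the O-protonated pyridone departs from the 4-methoxybenzyl carbon in an SN1 process helped by relief of the strain between the N-substituent and its two neighbours, anisole traps the cation by Friedel–Crafts alkylation, and neither C8–O (a cation there would adjoin a pyridinium ring) nor C5–H is labile, so both stereocentres persist.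

Compound list
1 | methyl (R)-glycidate | COC(=O)[C@H]1CO1 | starting material
2 | methyl (2R)-2-hydroxyhex-5-enoate | COC(=O)[C@H](O)CCC=C | intermediate
3 | methyl (2R)-2-[(tert-butyldimethylsilyl)oxy]hex-5-enoate | COC(=O)[C@H](O[Si](C)(C)C(C)(C)C)CCC=C | intermediate
4 | 3-methoxypentane-2,4-dione | CC(=O)C(OC)C(C)=O | starting material
5 | dilithio dianion of 3-methoxypentane-2,4-dione (C1 and C3 deprotonated; not isolated) | [Li+].[Li+].[CH2-]C(=O)[C-](OC)C(C)=O | intermediate
6 | (7R)-7-[(tert-butyldimethylsilyl)oxy]-3-methoxyundec-10-ene-2,4,6-trione (drawn as the triketo tautomer; C3 is labile) | CC(=O)C(OC)C(=O)CC(=O)[C@H](O[Si](C)(C)C(C)(C)C)CCC=C | intermediate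
7 | 4-methoxybenzylamine | NCc1ccc(OC)cc1 | starting material
8 | (2E,7R)-7-[(tert-butyldimethylsilyl)oxy]-3-methoxy-2-[(4-methoxybenzyl)amino]undeca-2,10-diene-4,6-dione (N–H chelated to the C4 carbonyl; not isolated) | C/C(NCc1ccc(OC)cc1)=C(OC)/C(=O)CC(=O)[C@H](O[Si](C)(C)C(C)(C)C)CCC=C | intermediate
9 | 6-{(1R)-1-[(tert-butyldimethylsilyl)oxy]pent-4-en-1-yl}-3-methoxy-1-(4-methoxybenzyl)-2-methylpyridin-4(1H)-one | COc1c(C)n(Cc2ccc(OC)cc2)c([C@H](O[Si](C)(C)C(C)(C)C)CCC=C)cc1=O | intermediate
10 | (2E,6R)-6-[(tert-butyldimethylsilyl)oxy]-6-[5-methoxy-1-(4-methoxybenzyl)-6-methyl-4-oxo-1,4-dihydropyridin-2-yl]hex-2-en-1-yl methyl carbonate | COc1c(C)n(Cc2ccc(OC)cc2)c([C@H](O[Si](C)(C)C(C)(C)C)CC/C=C/COC(=O)OC)cc1=O | intermediate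
11 | (5R,8R)-8-[(tert-butyldimethylsilyl)oxy]-5-ethenyl-3-methoxy-1-(4-methoxybenzyl)-2-methyl-5,6,7,8-tetrahydroquinolin-4(1H)-one (5,8-cis) | COc1c(C)n(Cc3ccc(OC)cc3)c2c(c1=O)[C@@H](C=C)CC[C@H]2O[Si](C)(C)C(C)(C)C | intermediate
12 | 5-phenyl-1-pentene | C=CCCCc1ccccc1 | starting material
13 | (5R,8R)-8-[(tert-butyldimethylsilyl)oxy]-3-methoxy-1-(4-methoxybenzyl)-2-methyl-5-[(1E)-5-phenylpent-1-en-1-yl]-5,6,7,8-tetrahydroquinolin-4(1H)-one | COc1c(C)n(Cc3ccc(OC)cc3)c2c(c1=O)[C@@H](/C=C/CCCc4ccccc4)CC[C@H]2O[Si](C)(C)C(C)(C)C | intermediate
14 | (5S,8R)-8-[(tert-butyldimethylsilyl)oxy]-3-methoxy-1-(4-methoxybenzyl)-2-methyl-5-(5-phenylpentyl)-5,6,7,8-tetrahydroquinolin-4(1H)-one | COc1c(C)n(Cc3ccc(OC)cc3)c2c(c1=O)[C@@H](CCCCCc4ccccc4)CC[C@H]2O[Si](C)(C)C(C)(C)C | intermediate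
15 | (5S,8R)-8-hydroxy-3-methoxy-1-(4-methoxybenzyl)-2-methyl-5-(5-phenylpentyl)-5,6,7,8-tetrahydroquinolin-4(1H)-one (not isolated) | COc1c(C)n(Cc3ccc(OC)cc3)c2c(c1=O)[C@@H](CCCCCc4ccccc4)CC[C@H]2O | intermediate
16 | (5S,8R)-8-hydroxy-3-methoxy-2-methyl-5-(5-phenylpentyl)-5,6,7,8-tetrahydroquinolin-4(1H)-one (CNP0518538.1) | COc1c(C)[nH]c2c(c1=O)[C@@H](CCCCCc1ccccc1)CC[C@H]2O | target

Total step count: 9
Longest linear sequence: 9 steps (1 → 16)

Steps most likely to fail

1. Step 6.
   - What may go wrong: C4a may be too weak a nucleophile for the iridium allyl. The complex would then stall, and hydrolysis of the carbonate or intermolecular O-allylation at C4=O would take over. Face discrimination may also be weak.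
   - Fallback (known chemistry, polarity at C4a reversed), from 9 back to 11. Iodination of 9 at C4a with N-iodosuccinimide (MeCN, 0 °C), the usual halogenation site of 4-pyridones, should give the iodopyridone F1.
   - Cross-metathesis of F1 with allyltrimethylsilane (second-generation Grubbs catalyst, CH2Cl2, 40 °C) should give the allylsilane F2.
   - An asymmetric intramolecular Heck reaction follows, with zerovalent palladium from Pd2(dba)3·CHCl3, the BINAP antipode matched to the cis isomer, Ag3PO4, DMF, 80 °C. It closes ring B by 6-exo carbopalladation. Loss of the silyl group replaces beta-hydride elimination, so the vinyl group forms and the route is rejoined at 11.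

2. Step 4.
   - What may go wrong: nitrogen may close slowly onto the hindered C8a ketone. That leaves time for retro-Claisen cleavage of the triketone by the amine and for enolisation toward C8, which erodes enantiopurity.
   - Fallback, from 6 back to 9. Acid-catalysed cyclodehydration of 6 (Amberlyst-15, 4 Å MS, CH2Cl2, rt) should give the gamma-pyranone F3. This is an aromatic, chromatographable compound with no enolisable ketone next to C8.
   - F3 tolerates the forcing oxygen-to-nitrogen exchange with 7 (EtOH/H2O, sealed tube, 100–120 °C). The exchange runs by addition, ring opening and ring closure and returns to 9.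

3. Step 3.
   - What may go wrong: proton transfer from the ester to the dianion may compete with acylation. This would stop conversion and scramble the C8 centre.
   - Fallback, from 3 back to 6. Reduction of 3 with DIBAL-H (CH2Cl2, −78 °C) gives the aldehyde F4, a far better electrophile.
   - F4 undergoes aldol addition with dianion 5 at −78 °C to give the aldol adduct F5, a mixture at the new carbinol carbon.
   - Oxidation of F5 with Dess–Martin periodinane (CH2Cl2, rt) removes that centre and returns to 6.

Further compounds
F1 | step 6 | 6-{(1R)-1-[(tert-butyldimethylsilyl)oxy]pent-4-en-1-yl}-5-iodo-3-methoxy-1-(4-methoxybenzyl)-2-methylpyridin-4(1H)-one | COc1c(C)n(Cc2ccc(OC)cc2)c([C@H](O[Si](C)(C)C(C)(C)C)CCC=C)c(I)c1=O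
F2 | step 6 | 6-{(1R,4E)-1-[(tert-butyldimethylsilyl)oxy]-6-(trimethylsilyl)hex-4-en-1-yl}-5-iodo-3-methoxy-1-(4-methoxybenzyl)-2-methylpyridin-4(1H)-one | COc1c(C)n(Cc2ccc(OC)cc2)c([C@H](O[Si](C)(C)C(C)(C)C)CC/C=C/C[Si](C)(C)C)c(I)c1=O
F3 | step 4 | 2-{(1R)-1-[(tert-butyldimethylsilyl)oxy]pent-4-en-1-yl}-5-methoxy-6-methyl-4H-pyran-4-one | COc1c(C)oc([C@H](O[Si](C)(C)C(C)(C)C)CCC=C)cc1=O
F4 | step 3 | (2R)-2-[(tert-butyldimethylsilyl)oxy]hex-5-enal | O=C[C@H](O[Si](C)(C)C(C)(C)C)CCC=C
F5 | step 3 | (7R)-7-[(tert-butyldimethylsilyl)oxy]-6-hydroxy-3-methoxyundec-10-ene-2,4-dione (mixture at C3 and C6) | CC(=O)C(OC)C(=O)CC(O)[C@H](O[Si](C)(C)C(C)(C)C)CCC=C
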